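**Plan**
- Cuts, in order: C7 CHO back to CH2OH; the indane C1–C2 bond (cation–olefin closure of a 1-aryl-7-prenylphthalan); the phthalan O2–C3 bond; the C1–C8 bond to ring B (aryllithium plus phthalide); the prenyl–ring A bond; the dioxane bonds O1–C2 and O4–C3.
- Forward: dioxane ring on ring B (steps 1–6), lactone ring and prenyl group on ring A (7–10), union and phthalan ring (11–13), cyclopentane ring last (14), then oxidation and desilylation (15–16).
- Stereochemistry: dioxane C2 (S) comes from the Sharpless epoxide of prenol, opened with inversion by the O1 phenoxide. Indane C1 (R) comes from an oxazaborolidine-set (S)-carbinol that becomes C1 of the (1S)-phthalan and is relayed with inversion in the ring closure, backed by a matched chiral acid.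
- Feature: in the indane (C1 aryl, C2 =CMe2, C3 H2, C6 OH, C7 CHO) C2, C3 and the isopropylidene are a prenyl group on C3a. C7, the other carbon ortho to C7a, can hold the leaving oxygen as the CH2–O of a phthalan, so both ortho arms of ring A face the two lobes of a C1 cation that O1 of ring B stabilizes.

Key step: step 14

Conventions: ring A is the oxygenated benzene ring of the phthalide, phthalan and indane; ring B is the benzene ring of the benzodioxane, numbered O1, C2 (carbinol side chain), C3, O4, C4a, C5, C6 (methyl), C7, C8 (bond to C1), C8a in every compound.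

Remark on the starting material: the target carries the O1–CH bond on the oxygen next to the biaryl-type bond, so the free phenol of the epoxide-opening precursor must be the oxygen ortho to bromine and the CH2 must go onto the other oxygen; 3-bromo-2-hydroxy-5-methylbenzaldehyde delivers this pattern.

Assumption: the route is written for the catalyst enantiomers that give the required facial senses in steps 12 and 14 (ring A as the large group toward the oxazaborolidine; the acid as the antipode matched with the invertive closure).

**Step 1**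
Reactants: 1 3-methylbut-2-en-1-ol
Product: 2 (R)-(3,3-dimethyloxiran-2-yl)methanol
Conditions: Ti(OiPr)4 (5 mol %), D-(−)-diethyl tartrate (6 mol %), t-BuOOH, 4 Å MS, CH2Cl2, −20 °C
Reagents that add atoms: tert-butyl hydroperoxide, CC(C)(C)OO
Why: Katsuki–Sharpless asymmetric epoxidation of a primary allylic alcohol, in which the D-tartrate titanium complex should deliver oxygen to the face that gives the (2R) epoxide.

**Step 2**
Reactants: 3 3-bromo-2-hydroxy-5-methylbenzaldehyde
Product: 4 3-bromo-5-methyl-2-(prop-2-enyloxy)benzaldehyde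
Conditions: allyl bromide, K2CO3, DMF, rt
Reagents that add atoms: allyl bromide, C=CCBr
Why: Williamson etherification of an acidic salicylaldehyde phenol masks the oxygen that will become O1 with a group removable under neutral palladium catalysis.

**Step 3**
Reactants: 4 3-bromo-5-methyl-2-(prop-2-enyloxy)benzaldehyde
Product: 6 3-bromo-5-methyl-2-(prop-2-enyloxy)phenol, via aryl formate 5 (not isolated)
Conditions: mCPBA, CH2Cl2, 0 °C → rt; then K2CO3 (cat.), MeOH, rt
Reagents that add atoms: 3-chloroperoxybenzoic acid, OOC(=O)c1cccc(Cl)c1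
Why: Baeyer–Villiger oxidation of an ortho-alkoxy benzaldehyde proceeds by aryl migration to the formate, whose methanolysis frees the oxygen that will become O4 while the terminal allyl alkene reacts far more slowly with the peracid.

**Step 4**
Reactants: 6 3-bromo-5-methyl-2-(prop-2-enyloxy)phenol; 2 (R)-(3,3-dimethyloxiran-2-yl)methanol
Product: 7 (2R)-2-{[3-bromo-5-methyl-2-(prop-2-enyloxy)phenoxy]methyl}-3,3-dimethyloxirane
Conditions: PPh3, DIAD, THF, 0 °C → rt
Reagents that add atoms: none
Why: Mitsunobu etherification joins the phenol to the primary carbinol carbon, forming the O4–C3 bond without touching the epoxide stereocentre.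

**Step 5**
Reactants: 7 (2R)-2-{[3-bromo-5-methyl-2-(prop-2-enyloxy)phenoxy]methyl}-3,3-dimethyloxirane
Product: 9 2-[(2S)-8-bromo-6-methyl-2,3-dihydro-1,4-benzodioxin-2-yl]propan-2-ol, via potassium phenoxide 8 (not isolated)
Conditions: Pd(PPh3)4 (5 mol %), K2CO3, MeOH, rt, then 45 °C
Reagents that add atoms: none
Why: Tsuji–Trost-type deallylation frees the O1 phenoxide, which opens the epoxide at its secondary carbon by 6-exo-tet SN2 attack rather than 7-endo attack at the tertiary carbon, so the dioxane ring closes with inversion to the (S) centre.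

**Step 6**
Reactants: 9 2-[(2S)-8-bromo-6-methyl-2,3-dihydro-1,4-benzodioxin-2-yl]propan-2-ol
Product: 10 triethylsilyl ether of 9
Conditions: Et3SiOTf, 2,6-lutidine, CH2Cl2, −78 → 0 °C
Reagents that add atoms: triethylsilyl trifluoromethanesulfonate, CC[Si](CC)(CC)OS(=O)(=O)C(F)(F)F
Why: silylation of the tertiary alcohol with a silyl triflate removes the acidic proton before halogen–lithium exchange and leaves only one hydrogen-bond donor in the later ionization.

**Step 7**
Reactants: 11 methyl 3-hydroxy-2-methylbenzoate
Product: 12 methyl 2-methyl-3-(triisopropylsilyloxy)benzoate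
Conditions: iPr3SiCl, imidazole, DMF, rt
Reagents that add atoms: triisopropylsilyl chloride, CC(C)[Si](Cl)(C(C)C)C(C)C
Why: phenol silylation installs a bulky ether that should survive radical bromination, organolithium addition and acid, and is removed by fluoride at the end.

**Step 8**
Reactants: 12 methyl 2-methyl-3-(triisopropylsilyloxy)benzoate
Product: 13 methyl 6-bromo-2-methyl-3-(triisopropylsilyloxy)benzoate
Conditions: NBS, MeCN, rt → 40 °C
Reagents that add atoms: N-bromosuccinimide, O=C1CCC(=O)N1Br
Why: electrophilic aromatic bromination is directed para to the silyloxy group, the ortho position being screened by the triisopropylsilyl group, as known for the corresponding 3-alkoxy-2-methylbenzoates.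

**Step 9**
Reactants: 13 methyl 6-bromo-2-methyl-3-(triisopropylsilyloxy)benzoate
Product: 15 7-bromo-4-(triisopropylsilyloxy)isobenzofuran-1(3H)-one, via benzylic bromide 14 (not isolated)
Conditions: NBS, AIBN, PhCF3, 85 °C; then CaCO3, dioxane/H2O, 100 °C
Reagents that add atoms: water, O
Why: Wohl–Ziegler bromination of the only benzylic methyl group followed by buffered hydrolytic lactonization onto the neighbouring ester is the standard way from ortho-toluates to phthalides.

**Step 10**
Reactants: 15 7-bromo-4-(triisopropylsilyloxy)isobenzofuran-1(3H)-one; 16 1-bromo-3-methylbut-2-ene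
Product: 18 7-(3-methylbut-2-enyl)-4-(triisopropylsilyloxy)isobenzofuran-1(3H)-one, via prenylzinc bromide 17 (not isolated)
Conditions: 16, Zn dust, LiCl, THF, 0 °C; then 15, Pd(OAc)2 (2 mol %), 2-dicyclohexylphosphino-2′,6′-bis(dimethylamino)biphenyl (4 mol %), THF, rt
Reagents that add atoms: none
Why: Negishi coupling of an allylic zinc halide with an aryl bromide under a bulky biarylphosphine is known to couple through the primary terminus and to tolerate ester-type carbonyl groups, giving the linear prenyl arene.

**Step 11**
Reactants: 10 triethylsilyl ether of 9; 18 7-(3-methylbut-2-enyl)-4-(triisopropylsilyloxy)isobenzofuran-1(3H)-one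
Product: 21 hydroxy ketone [2-(hydroxymethyl)-6-prenyl-3-(triisopropylsilyloxy)phenyl](benzodioxan-8-yl)methanone, via aryllithium 19 (not isolated), via lithium lactolate 20 (not isolated)
Conditions: 10, n-BuLi, THF, −78 °C; then 18, −78 → −40 °C; aq NH4Cl
Reagents that add atoms: none
Why: bromine–lithium exchange followed by addition of the aryllithium to the lactone carbonyl forms the C1–C8 bond, and the tetrahedral lactolate blocks a second addition and opens to the hydroxy ketone (in ring–chain equilibrium with its lactol) on work-up.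

**Step 12**
Reactants: 21 hydroxy ketone
Product: 22 (S)-diol, (S)-[2-(hydroxymethyl)-6-prenyl-3-(triisopropylsilyloxy)phenyl](benzodioxan-8-yl)methanol
Conditions: 1-methyl-3,3-diphenyltetrahydro-1H,3H-pyrrolo[1,2-c][1,3,2]oxazaborole (20 mol %, antipode chosen for the (S)-carbinol), catecholborane (3 equiv), toluene, −40 → 0 °C
Reagents that add atoms: none
Why: Corey–Bakshi–Shibata reduction of a diaryl ketone, in which the twisted, doubly ortho-substituted ring A should act as the large group so that the appropriate catalyst enantiomer gives the (S)-carbinol, while catecholborane caps the primary hydroxyl without creating a second hydride donor and does not hydroborate the prenyl alkene at this temperature.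

**Step 13**
Reactants: 22 (S)-diol
Product: 24 (1S)-1-(benzodioxan-8-yl)-7-prenyl-4-(triisopropylsilyloxy)-1,3-dihydroisobenzofuran, via primary mesylate 23 (not isolated)
Conditions: MsCl (1.05 equiv), Et3N, CH2Cl2, −20 °C → rt
Reagents that add atoms: none
Why: selective sulfonylation of the unhindered primary benzylic alcohol and intramolecular Williamson etherification (5-exo-tet) by the carbinol oxygen close the phthalan without breaking the C1–O bond, so the carbinol configuration is retained as (1S).

**Step 14**
Reactants: 24 (1S)-1-(benzodioxan-8-yl)-7-prenyl-4-(triisopropylsilyloxy)-1,3-dihydroisobenzofuran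
Product: 25 (1R)-1-(benzodioxan-8-yl)-7-(hydroxymethyl)-2-(propan-2-ylidene)-6-(triisopropylsilyloxy)indane
Conditions: imidodiphosphorimidate HN[P(=NSO2CF3)(O2C20H10Ar2)]2 from two like-configured 3,3′-diaryl-1,1′-bi-2-naphthol units, Ar = 3,5-bis(trifluoromethyl)phenyl (5 mol %, the matched enantiomer), CHCl3, −40 °C
Reagents that add atoms: none
Why: Proposed new method: protonation of the phthalan oxygen by the confined acid and C1–O heterolysis give a benzhydryl cation stabilized by O1 of ring B, with ring A turned out of the cation plane so that the departing CH2OH arm and the prenyl arm lie on the two lobes of the empty C1 orbital; the alkene CH carbon adds to the lobe opposite the leaving oxygen and the resulting tertiary cation gives up the C2 proton to the chiral anion, which regenerates the acid. The closest known reaction type is the acid-triggered ionization of benzhydryl ethers with cation–olefin (Prins-type) closure to 1-arylindanes, together with counter-anion-directed cyclizations catalysed by imidodiphosphorimidates; what has not been shown is the transfer of configuration from a 1-arylphthalan. The cyclopentane ring closes in the 5-exo-trig mode through the new C1–C2 bond. The new C1 stereocentre is controlled by the (1S) configuration of 24, relayed with inversion to (1R) because re-closure to the phthalan only returns the same epimer and rotation about the C1–ring A bond is held back by the two ortho arms, and it is reinforced by the matched anion hydrogen-bonded to the freed CH2OH, the only donor left by the two silyl ethers. The step needs Markovnikov attack (secured by the tertiary cation at CMe2), proton loss toward the tetrasubstituted exocyclic alkene (an isopropenyl isomer would be reprotonated to the same cation) and no drift to the indene, which the low temperature, the low acid loading and the weakly basic anion are meant to secure.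

**Step 15**
Reactants: 25 (1R)-indane alcohol
Product: 26 (1R)-1-(benzodioxan-8-yl)-2-(propan-2-ylidene)-6-(triisopropylsilyloxy)indane-7-carbaldehyde
Conditions: MnO2 (activated, excess), CH2Cl2, rt
Reagents that add atoms: none
Why: MnO2 oxidation is selective for the benzylic primary alcohol and stops at the aldehyde under neutral conditions that leave the exocyclic alkene and the C1 hydrogen untouched.

**Step 16**
Reactants: 26 silylated aldehyde
Product: 27 Diaporindene G
Conditions: Bu4NF, AcOH (1:1), THF, 0 °C → rt
Reagents that add atoms: none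
Why: buffered fluoride desilylation cleaves the aryl triisopropylsilyl ether and the tertiary triethylsilyl ether without acid or strong base, so neither the alkene position nor the C1 configuration should be disturbed.

**Compound list**
1 | 3-methylbut-2-en-1-ol | CC(C)=CCO | starting material
2 | (R)-(3,3-dimethyloxiran-2-yl)methanol | OC[C@H]1OC1(C)C | intermediate
3 | 3-bromo-2-hydroxy-5-methylbenzaldehyde | Cc1cc(Br)c(O)c(C=O)c1 | starting material
4 | 3-bromo-5-methyl-2-(prop-2-enyloxy)benzaldehyde | Cc1cc(Br)c(OCC=C)c(C=O)c1 | intermediate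
5 | 3-bromo-5-methyl-2-(prop-2-enyloxy)phenyl formate | Cc1cc(Br)c(OCC=C)c(OC=O)c1 | intermediate
6 | 3-bromo-5-methyl-2-(prop-2-enyloxy)phenol | Cc1cc(Br)c(OCC=C)c(O)c1 | intermediate
7 | (2R)-2-{[3-bromo-5-methyl-2-(prop-2-enyloxy)phenoxy]methyl}-3,3-dimethyloxirane | Cc1cc(Br)c(OCC=C)c(OC[C@H]2OC2(C)C)c1 | intermediate
8 | potassium 2-bromo-6-{[(2R)-3,3-dimethyloxiran-2-yl]methoxy}-4-methylphenoxide | Cc1cc(Br)c([O-])c(OC[C@H]2OC2(C)C)c1.[K+] | intermediate
9 | 2-[(2S)-8-bromo-6-methyl-2,3-dihydro-1,4-benzodioxin-2-yl]propan-2-ol | Brc1cc(C)cc2c1O[C@H](C(C)(C)O)CO2 | intermediate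
10 | triethylsilyl ether of 9, (2S)-8-bromo-6-methyl-2-[2-(triethylsilyloxy)propan-2-yl]-2,3-dihydro-1,4-benzodioxine | Brc1cc(C)cc2c1O[C@H](C(C)(C)O[Si](CC)(CC)CC)CO2 | intermediate
11 | methyl 3-hydroxy-2-methylbenzoate | COC(=O)c1cccc(O)c1C | starting material
12 | methyl 2-methyl-3-(triisopropylsilyloxy)benzoate | COC(=O)c1cccc(O[Si](C(C)C)(C(C)C)C(C)C)c1C | intermediate
13 | methyl 6-bromo-2-methyl-3-(triisopropylsilyloxy)benzoate | COC(=O)c1c(Br)ccc(O[Si](C(C)C)(C(C)C)C(C)C)c1C | intermediate
14 | methyl 6-bromo-2-(bromomethyl)-3-(triisopropylsilyloxy)benzoate | COC(=O)c1c(Br)ccc(O[Si](C(C)C)(C(C)C)C(C)C)c1CBr | intermediate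
15 | 7-bromo-4-(triisopropylsilyloxy)isobenzofuran-1(3H)-one | O=C1OCc2c(O[Si](C(C)C)(C(C)C)C(C)C)ccc(Br)c12 | intermediate
16 | 1-bromo-3-methylbut-2-ene | CC(C)=CCBr | starting material
17 | (3-methylbut-2-enyl)zinc bromide | CC(C)=CC[Zn]Br | intermediate
18 | 7-(3-methylbut-2-enyl)-4-(triisopropylsilyloxy)isobenzofuran-1(3H)-one | CC(C)=CCc1ccc(O[Si](C(C)C)(C(C)C)C(C)C)c2c1C(=O)OC2 | intermediate
19 | aryllithium, 10 with lithium in place of bromine at C8 | [Li]c1cc(C)cc2c1O[C@H](C(C)(C)O[Si](CC)(CC)CC)CO2 | intermediate
20 | lithium lactolate, lithium 1-(benzodioxan-8-yl)-7-prenyl-4-(triisopropylsilyloxy)-1,3-dihydroisobenzofuran-1-olate | CC(C)=CCc1ccc(O[Si](C(C)C)(C(C)C)C(C)C)c2c1C(O[Li])(OC2)c1cc(C)cc2c1O[C@H](C(C)(C)O[Si](CC)(CC)CC)CO2 | intermediate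
21 | hydroxy ketone, [2-(hydroxymethyl)-6-prenyl-3-(triisopropylsilyloxy)phenyl]{(2S)-6-methyl-2-[2-(triethylsilyloxy)propan-2-yl]benzodioxan-8-yl}methanone | CC(C)=CCc1ccc(O[Si](C(C)C)(C(C)C)C(C)C)c(CO)c1C(=O)c1cc(C)cc2c1O[C@H](C(C)(C)O[Si](CC)(CC)CC)CO2 | intermediate
22 | (S)-diol, the (S)-carbinol from 21 | CC(C)=CCc1ccc(O[Si](C(C)C)(C(C)C)C(C)C)c(CO)c1[C@H](O)c1cc(C)cc2c1O[C@H](C(C)(C)O[Si](CC)(CC)CC)CO2 | intermediate
23 | primary mesylate of 22 | CC(C)=CCc1ccc(O[Si](C(C)C)(C(C)C)C(C)C)c(COS(C)(=O)=O)c1[C@H](O)c1cc(C)cc2c1O[C@H](C(C)(C)O[Si](CC)(CC)CC)CO2 | intermediate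
24 | (1S)-1-{(2S)-6-methyl-2-[2-(triethylsilyloxy)propan-2-yl]benzodioxan-8-yl}-7-prenyl-4-(triisopropylsilyloxy)-1,3-dihydroisobenzofuran | CC(C)=CCc1ccc(O[Si](C(C)C)(C(C)C)C(C)C)c2c1[C@H](OC2)c1cc(C)cc2c1O[C@H](C(C)(C)O[Si](CC)(CC)CC)CO2 | intermediate
25 | (1R)-1-{(2S)-6-methyl-2-[2-(triethylsilyloxy)propan-2-yl]benzodioxan-8-yl}-7-(hydroxymethyl)-2-(propan-2-ylidene)-6-(triisopropylsilyloxy)indane | CC(C)=C1Cc2ccc(O[Si](C(C)C)(C(C)C)C(C)C)c(CO)c2[C@@H]1c1cc(C)cc2c1O[C@H](C(C)(C)O[Si](CC)(CC)CC)CO2 | intermediate
26 | the 7-carbaldehyde corresponding to 25 | CC(C)=C1Cc2ccc(O[Si](C(C)C)(C(C)C)C(C)C)c(C=O)c2[C@@H]1c1cc(C)cc2c1O[C@H](C(C)(C)O[Si](CC)(CC)CC)CO2 | intermediate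
27 | Diaporindene G, (1R)-6-hydroxy-1-[(2S)-2-(2-hydroxypropan-2-yl)-6-methylbenzodioxan-8-yl]-2-(propan-2-ylidene)indane-7-carbaldehyde | CC(C)=C1Cc2ccc(O)c(C=O)c2[C@@H]1c1cc(C)cc2c1O[C@H](C(C)(C)O)CO2 | target

**Step count**
Total: 16 steps. Longest linear sequence: 11 steps (from 3 through steps 2–6 and 11–16).

**Steps most likely to fail**

Step 14. The configurational relay may be lost if the cation rotates about the C1–ring A bond before the ring closes, and the exocyclic double bond may migrate into the ring under the acid. Fallback: setting out from 24, the closure is run with a simple achiral acid of the kind long used for benzhydryl cation–olefin cyclizations (diphenyl hydrogen phosphate, CH2Cl2, −20 °C), accepting that 25 is then accompanied by its C1 epimer, the (1S)-indane alcohol F1. The mixture is esterified at the primary alcohol with (R)-O-methylmandelic acid (DCC, DMAP, CH2Cl2) to the (1R)-indane mandelate F2 and the (1S)-indane mandelate F3, which carry the new chiral group next to C1 and are separated by chromatography. LiBH4 (THF, 0 °C) then cleaves F2 reductively and the route is rejoined at 25.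

Step 12. Hydride transfer to the doubly flanked carbonyl may be sluggish or poorly face-selective. Fallback: from 21, NaBH4 (THF/MeOH, 0 °C → rt) reduces without facial bias and gives 22 together with its carbinol epimer, the (R)-diol F4. The two are diastereomers because of the dioxane centre and are separated by preparative HPLC, and the (S) isomer re-enters the route as 22.

Step 10. The allylic zinc reagent may couple through its tertiary terminus or add to the lactone carbonyl. Fallback: from 15, Stille coupling with allyltributylstannane (Pd(PPh3)4, toluene, 100 °C), which has no regiochemical ambiguity and leaves the lactone alone, gives 7-allyl-4-(triisopropylsilyloxy)phthalide F5. Cross-metathesis with 2-methylbut-2-ene (second-generation Grubbs catalyst, 40 °C) converts the allyl into the prenyl group and returns to 18.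

**Further compounds**
F1 | step 14 | (1S)-indane alcohol, C1 epimer of 25 | CC(C)=C1Cc2ccc(O[Si](C(C)C)(C(C)C)C(C)C)c(CO)c2[C@H]1c1cc(C)cc2c1O[C@H](C(C)(C)O[Si](CC)(CC)CC)CO2
F2 | step 14 | (1R)-indane mandelate, (R)-O-methylmandelate of 25 | CC(C)=C1Cc2ccc(O[Si](C(C)C)(C(C)C)C(C)C)c(COC(=O)[C@H](OC)c3ccccc3)c2[C@@H]1c1cc(C)cc2c1O[C@H](C(C)(C)O[Si](CC)(CC)CC)CO2
F3 | step 14 | (1S)-indane mandelate, (R)-O-methylmandelate of F1 | CC(C)=C1Cc2ccc(O[Si](C(C)C)(C(C)C)C(C)C)c(COC(=O)[C@H](OC)c3ccccc3)c2[C@H]1c1cc(C)cc2c1O[C@H](C(C)(C)O[Si](CC)(CC)CC)CO2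
F4 | step 12 | (R)-diol, carbinol epimer of 22 | CC(C)=CCc1ccc(O[Si](C(C)C)(C(C)C)C(C)C)c(CO)c1[C@@H](O)c1cc(C)cc2c1O[C@H](C(C)(C)O[Si](CC)(CC)CC)CO2
F5 | step 10 | 7-allyl-4-(triisopropylsilyloxy)isobenzofuran-1(3H)-one | C=CCc1ccc(O[Si](C(C)C)(C(C)C)C(C)C)c2c1C(=O)OC2
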